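**Retrosynthetic overview**
- Target ⇐ acetonide removal ⇐ Heck union of a 4‑vinyl core enamide with a (2E,4E)‑5‑bromodienamide that already carries the 2‑amino‑3‑hydroxycyclopentenone ring (from cyclopentane‑1,3‑dione).
- Core enamide ⇐ copper‑catalysed amidation of an α‑iodoenone with (2E,4R,6S)‑4,6‑dimethyldec‑2‑enamide (two zirconium‑catalysed carboaluminations from hex‑1‑ene).
- Iodoenone ⇐ enone ⇐ allylic oxidation of the cis‑diol acetonide ⇐ anti‑selective reduction of (S)‑2‑alkoxy‑2‑vinylcyclohex‑3‑enone.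
- Key step: Pd‑catalysed enantioselective semipinacol (Wagner–Meerwein) ring expansion, cyclopentenol → cyclohexenone, which sets the quaternary carbinol C‑4; the substrate comes from cyclopent‑2‑enone and a lithiated alkoxyallene.
- Ring order: six‑membered core first (by ring expansion), then the temporary dioxolane; the cyclopentenone ring is carried in intact.

Assumption: the (R,R) ligand in step 2 and the (+)/(−) zirconocene pairing in steps 7 and 8 are taken to give the configurations drawn; if a first run shows the opposite sense, the enantiomeric catalyst is used.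

**Core**

Step 1
Reactants: 1 3-(1-ethoxyethoxy)prop-1-yne (propargyl alcohol bought as its 1-ethoxyethyl (EE) ether); 2 cyclopent-2-en-1-one
Product: 5 1-[1-(1-ethoxyethoxy)propa-1,2-dien-1-yl]cyclopent-2-en-1-ol, via allenyl ether 3 (not isolated), via lithioallene 4 (not isolated)
Conditions: KOtBu (10 mol%), THF, 0 °C→rt; n-BuLi, −78 °C; then 2, −78 °C; H2O quench, Et3N-buffered work-up
Reagents that add atoms: none
Why: Base-catalysed propargyl→allenyl ether isomerisation, α-lithiation and 1,2-addition of the hard lithioallene (acyl-anion equivalent) to the enone carbonyl; the racemic carbinol centre and the EE epimers are inconsequential because the carbinol carbon becomes C=O in step 2.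

Step 2
Reactants: 5 1-[1-(1-ethoxyethoxy)propa-1,2-dien-1-yl]cyclopent-2-en-1-ol
Product: 6 (2S)-2-ethenyl-2-(1-ethoxyethoxy)cyclohex-3-en-1-one
Conditions: Pd2(dba)3·CHCl3 (2.5 mol%), (R,R)-DACH-phenyl Trost ligand (7.5 mol%), PhCO2H (10 mol%), Et3N (10 mol%), ClCH2CH2Cl, 50 °C
Reagents that add atoms: none
Why: Proposed new method: a Pd–H species (zerovalent palladium plus PhCO2H) hydropalladates the distal C=C of the alkoxyallene to a 1-alkoxy-π-allylpalladium (oxocarbenium-like) whose faces equilibrate through the unsubstituted CH2 terminus, and the ring alkenyl carbon then shifts 1,2 from the carbinol to the alkoxy-bearing allyl terminus anti to Pd inside the chiral pocket (semipinacol/Wagner–Meerwein ring expansion 5→6), forming the cyclohexenone ring and the (S) quaternary C–O centre while the racemic carbinol centre is erased; the closest known reaction is the Pd-catalysed asymmetric Wagner–Meerwein shift of 1-(1-alkoxyallenyl)cyclobutanols to 2-alkoxy-2-vinylcyclopentanones, not shown for strain-free cyclopentenols, where the high migratory aptitude of the sp2 carbon and C=O formation must supply the driving force.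

Step 3
Reactants: 6 (2S)-2-ethenyl-2-(1-ethoxyethoxy)cyclohex-3-en-1-one
Product: 7 (1R,2S)-2-ethenyl-2-(1-ethoxyethoxy)cyclohex-3-en-1-ol
Conditions: K(s-Bu)3BH, THF, −78 °C; H2O
Reagents that add atoms: none
Why: Non-chelating hydride reduction under Felkin–Anh (polar) control: hydride enters anti to the pseudo-axial C–O bond of the α-alkoxy ketone, so the new OH is cis to the tertiary oxygen (sets C-5, R).

Step 4
Reactants: 7 (1R,2S)-2-ethenyl-2-(1-ethoxyethoxy)cyclohex-3-en-1-ol
Product: 9 (3aR,7aS)-7a-ethenyl-2,2-dimethyl-3a,4,5,7a-tetrahydro-1,3-benzodioxole, via diol 8 (not isolated)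
Conditions: PPTS (10 mol%), MeOH, rt; evaporate; 2,2-dimethoxypropane, acetone, PPTS, rt
Reagents that add atoms: 2,2-dimethoxypropane, COC(C)(C)OC
Why: Mild acetal exchange removes EE without ionising the bis-allylic tertiary alcohol, and the cis-1,2-diol is trapped as the isopropylidene acetal (only a cis diol closes, so it also proves the step 3 outcome).

Step 5
Reactants: 9 (3aR,7aS)-7a-ethenyl-2,2-dimethyl-3a,4,5,7a-tetrahydro-1,3-benzodioxole
Product: 10 (3aR,7aS)-7a-ethenyl-2,2-dimethyl-3a,7a-dihydro-1,3-benzodioxol-5(4H)-one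
Conditions: Rh2(cap)4 (dirhodium tetracaprolactamate, 1 mol%), t-BuOOH (5 equiv), K2CO3, CH2Cl2, rt
Reagents that add atoms: tert-butyl hydroperoxide, CC(C)(C)OO
Why: Radical allylic C–H oxidation at the only allylic CH2; as with 3,3-disubstituted cyclohexenes, the quaternary neighbour directs peroxide trapping to the remote terminus and gives the 4,4-disubstituted enone, while the vinyl group has no allylic hydrogen.

Step 6
Reactants: 10 (3aR,7aS)-7a-ethenyl-2,2-dimethyl-3a,7a-dihydro-1,3-benzodioxol-5(4H)-one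
Product: 11 (3aR,7aS)-7a-ethenyl-6-iodo-2,2-dimethyl-3a,7a-dihydro-1,3-benzodioxol-5(4H)-one
Conditions: I2, pyridine, CH2Cl2, 0 °C→rt
Reagents that add atoms: iodine, II
Why: Johnson α-iodination of an enone (pyridine conjugate addition, enolate iodination, elimination), which works on 4,4-disubstituted cyclohexenones.

**Upper amide**

Step 7
Reactants: 12 hex-1-ene; 13 bromoethene (vinyl bromide)
Product: 15 (4S)-4-methyloct-1-ene, via methylhexylalane 14 (not isolated)
Conditions: AlMe3, (+)-(NMI)2ZrCl2 [(+)-bis(1-neomenthylindenyl)zirconium dichloride, 4 mol%], methylaluminoxane, CH2Cl2, 0→23 °C; evaporate; Zn(OTf)2, DMF, 70 °C; then 13, PdCl2(DPEphos) (3 mol%), i-Bu2AlH (6 mol%), 23 °C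
Reagents that add atoms: trimethylaluminium, C[Al](C)C
Why: Zirconium-catalysed asymmetric carboalumination (ZACA) sets the butyl/methyl centre under catalyst control (about 75–80% ee, upgraded in step 8), followed by zinc-promoted Pd-catalysed cross-coupling of the alkylalane with vinyl bromide (Negishi-type).

Step 8
Reactants: 15 (4S)-4-methyloct-1-ene
Product: 17 (2R,4S)-2,4-dimethyloctan-1-ol, via dimethyloctylalane 16 (not isolated)
Conditions: AlMe3, (−)-(NMI)2ZrCl2 (4 mol%), methylaluminoxane, CH2Cl2, 0→23 °C; then O2, 0 °C; aq. HCl; chromatography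
Reagents that add atoms: trimethylaluminium, C[Al](C)C; dioxygen, O=O
Why: Second ZACA with the enantiomeric catalyst sets the second methyl centre anti to the first, and C–Al oxidation proceeds with retention; the minor enantiomer from step 7 ends mainly in the syn diastereomer, which chromatography removes (statistical amplification to about 96% ee or better).

Step 9
Reactants: 17 (2R,4S)-2,4-dimethyloctan-1-ol
Product: 19 (2E,4R,6S)-4,6-dimethyldec-2-enamide, via aldehyde 18 (not isolated)
Conditions: Dess–Martin periodinane, NaHCO3, CH2Cl2, rt; then Ph3P=CHCONH2, rt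
Reagents that add atoms: (carbamoylmethylene)triphenylphosphorane, NC(=O)C=P(c1ccccc1)(c1ccccc1)c1ccccc1
Why: Dess–Martin oxidation followed in the same flask by Wittig olefination with a stabilised ylide gives the (E)-enamide without epimerising the α-methyl aldehyde.

**Enamide formation**

Step 10
Reactants: 11 (3aR,7aS)-7a-ethenyl-6-iodo-2,2-dimethyl-3a,7a-dihydro-1,3-benzodioxol-5(4H)-one; 19 (2E,4R,6S)-4,6-dimethyldec-2-enamide
Product: 20 (2E,4R,6S)-N-[(3aR,7aS)-7a-ethenyl-2,2-dimethyl-5-oxo-3a,4,5,7a-tetrahydro-1,3-benzodioxol-6-yl]-4,6-dimethyldec-2-enamide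
Conditions: CuI (10 mol%), N,N′-dimethylethylenediamine (20 mol%), Cs2CO3, THF, 65 °C
Reagents that add atoms: none
Why: Copper-catalysed Goldberg–Buchwald amidation of an alkenyl iodide with a primary amide, with retention of alkene position; the cis-fused acetonide simply re-closes by oxa-Michael addition if base triggers β-alkoxide elimination.

**Lower bromodienamide**

Step 11
Reactants: 21 potassium (1E,3E)-5-oxopenta-1,3-dien-1-olate (glutaconaldehyde potassium salt)
Product: 22 (2E,4E)-5-bromopenta-2,4-dienal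
Conditions: PPh3, Br2, CH2Cl2, 0 °C→rt
Reagents that add atoms: bromine, BrBr
Why: Deoxybromination of the vinylogous carboxylate (O-phosphonium formation, then addition–elimination by bromide), which settles to the (E,E) isomer.

Step 12
Reactants: 22 (2E,4E)-5-bromopenta-2,4-dienal
Product: 23 (2E,4E)-5-bromopenta-2,4-dienoic acid
Conditions: NaClO2, NaH2PO4, 2-methylbut-2-ene, t-BuOH/H2O, rt
Reagents that add atoms: sodium chlorite, [Na+].[O-]Cl=O
Why: Pinnick oxidation of an enal to the acid without touching the alkenyl bromide or the alkene geometry.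

Step 13
Reactants: 24 cyclopentane-1,3-dione
Product: 25 2-(hydroxyimino)cyclopentane-1,3-dione
Conditions: NaNO2, aq. HCl, 0 °C
Reagents that add atoms: sodium nitrite, [Na+].[O-]N=O
Why: Nitrosation of the active methylene of a 1,3-dione, followed by tautomerisation to the oxime.

Step 14
Reactants: 25 2-(hydroxyimino)cyclopentane-1,3-dione
Product: 26 2-amino-3-hydroxycyclopent-2-en-1-one hydrochloride
Conditions: H2 (1 atm), 10% Pd/C, MeOH, HCl (1.1 equiv), rt
Reagents that add atoms: hydrogen chloride, Cl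
Why: Catalytic hydrogenation of an α-oximino ketone to the α-amino ketone (Knorr-type), trapped as the stable enol hydrochloride.

Step 15
Reactants: 23 (2E,4E)-5-bromopenta-2,4-dienoic acid; 26 2-amino-3-hydroxycyclopent-2-en-1-one hydrochloride
Product: 28 (2E,4E)-5-bromo-N-(2-hydroxy-5-oxocyclopent-1-en-1-yl)penta-2,4-dienamide, via acid chloride 27 (not isolated)
Conditions: (COCl)2, DMF (cat.), CH2Cl2, 0 °C→rt, evaporate; then 26, Et3N, THF, 0 °C→rt
Reagents that add atoms: none
Why: Acid chloride formation and N-acylation of the weakly nucleophilic vinylogous-amide amine; any O-acyl material rearranges or hydrolyses to the N-acyl enol.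

**Endgame**

Step 16
Reactants: 20 (2E,4R,6S)-N-[(3aR,7aS)-7a-ethenyl-2,2-dimethyl-5-oxo-3a,4,5,7a-tetrahydro-1,3-benzodioxol-6-yl]-4,6-dimethyldec-2-enamide; 28 (2E,4E)-5-bromo-N-(2-hydroxy-5-oxocyclopent-1-en-1-yl)penta-2,4-dienamide
Product: 29 (2E,4R,6S)-N-[(3aR,7aS)-7a-[(1E,3E,5E)-7-[(2-hydroxy-5-oxocyclopent-1-en-1-yl)amino]-7-oxohepta-1,3,5-trien-1-yl]-2,2-dimethyl-5-oxo-3a,4,5,7a-tetrahydro-1,3-benzodioxol-6-yl]-4,6-dimethyldec-2-enamide
Conditions: Pd(OAc)2 (10 mol%), n-Bu4NCl, K2CO3, DMF, 45 °C; aq. NaH2PO4 work-up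
Reagents that add atoms: none
Why: Heck reaction under Jeffery conditions: the alkenylpalladium adds to the terminal CH2, Pd ends next to the quaternary carbon, and β-hydride elimination can therefore only give the conjugated (E)-alkene; the internal disubstituted alkenes of 28 and 20 are much poorer acceptors.

Step 17
Reactants: 29 (2E,4R,6S)-N-[(3aR,7aS)-7a-[(1E,3E,5E)-7-[(2-hydroxy-5-oxocyclopent-1-en-1-yl)amino]-7-oxohepta-1,3,5-trien-1-yl]-2,2-dimethyl-5-oxo-3a,4,5,7a-tetrahydro-1,3-benzodioxol-6-yl]-4,6-dimethyldec-2-enamide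
Product: 30 (2E,4R,6S)-N-[(3S,4R)-3,4-dihydroxy-3-[(1E,3E,5E)-7-[(2-hydroxy-5-oxocyclopent-1-en-1-yl)amino]-7-oxohepta-1,3,5-trien-1-yl]-6-oxocyclohex-1-en-1-yl]-4,6-dimethyldec-2-enamide
Conditions: AcOH/H2O (4:1), 35 °C
Reagents that add atoms: none
Why: Acid hydrolysis of the cis-fused isopropylidene acetal; ionisation at C-4 is disfavoured by the electron-poor enone, and no stereocentre is touched.

**Compound list**
1 | 3-(1-ethoxyethoxy)prop-1-yne (EE-protected propargyl alcohol, racemic acetal) | C#CCOC(C)OCC | starting material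
2 | cyclopent-2-en-1-one | O=C1C=CCC1 | starting material
3 | 1-(1-ethoxyethoxy)propa-1,2-diene | C=C=COC(C)OCC | intermediate (not isolated)
4 | [1-(1-ethoxyethoxy)propa-1,2-dien-1-yl]lithium | [Li]C(OC(C)OCC)=C=C | intermediate (not isolated)
5 | 1-[1-(1-ethoxyethoxy)propa-1,2-dien-1-yl]cyclopent-2-en-1-ol (racemic carbinol, EE epimers) | OC1(C=CCC1)C(OC(C)OCC)=C=C | intermediate
6 | (2S)-2-ethenyl-2-(1-ethoxyethoxy)cyclohex-3-en-1-one (EE epimers) | C1=C[C@@](OC(C)OCC)(C=C)C(=O)CC1 | intermediate
7 | (1R,2S)-2-ethenyl-2-(1-ethoxyethoxy)cyclohex-3-en-1-ol (EE epimers) | C1=C[C@@](OC(C)OCC)(C=C)[C@H](O)CC1 | intermediate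
8 | (1S,6R)-1-ethenylcyclohex-2-ene-1,6-diol | C1=C[C@@](O)(C=C)[C@H](O)CC1 | intermediate (not isolated)
9 | (3aR,7aS)-7a-ethenyl-2,2-dimethyl-3a,4,5,7a-tetrahydro-1,3-benzodioxole | C1=C[C@@]2(OC(C)(C)O[C@@H]2CC1)C=C | intermediate
10 | (3aR,7aS)-7a-ethenyl-2,2-dimethyl-3a,7a-dihydro-1,3-benzodioxol-5(4H)-one | C1=C[C@@]2(OC(C)(C)O[C@@H]2CC1=O)C=C | intermediate
11 | (3aR,7aS)-7a-ethenyl-6-iodo-2,2-dimethyl-3a,7a-dihydro-1,3-benzodioxol-5(4H)-one | IC1=C[C@@]2(OC(C)(C)O[C@@H]2CC1=O)C=C | intermediate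
12 | hex-1-ene | CCCCC=C | starting material
13 | bromoethene (vinyl bromide) | C=CBr | starting material
14 | dimethyl[(2S)-2-methylhexyl]alumane | CCCC[C@H](C)C[Al](C)C | intermediate (not isolated)
15 | (4S)-4-methyloct-1-ene | CCCC[C@H](C)CC=C | intermediate
16 | [(2R,4S)-2,4-dimethyloctyl]dimethylalumane | CCCC[C@H](C)C[C@@H](C)C[Al](C)C | intermediate (not isolated)
17 | (2R,4S)-2,4-dimethyloctan-1-ol | CCCC[C@H](C)C[C@@H](C)CO | intermediate
18 | (2R,4S)-2,4-dimethyloctanal | CCCC[C@H](C)C[C@@H](C)C=O | intermediate (not isolated)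
19 | (2E,4R,6S)-4,6-dimethyldec-2-enamide | CCCC[C@H](C)C[C@@H](C)/C=C/C(N)=O | intermediate
20 | (2E,4R,6S)-N-[(3aR,7aS)-7a-ethenyl-2,2-dimethyl-5-oxo-3a,4,5,7a-tetrahydro-1,3-benzodioxol-6-yl]-4,6-dimethyldec-2-enamide | CCCC[C@H](C)C[C@@H](C)/C=C/C(=O)NC1=C[C@@]2(OC(C)(C)O[C@@H]2CC1=O)C=C | intermediate
21 | potassium (1E,3E)-5-oxopenta-1,3-dien-1-olate (glutaconaldehyde potassium salt) | [K+].[O-]/C=C/C=C/C=O | starting material
22 | (2E,4E)-5-bromopenta-2,4-dienal | Br/C=C/C=C/C=O | intermediate
23 | (2E,4E)-5-bromopenta-2,4-dienoic acid | Br/C=C/C=C/C(O)=O | intermediate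
24 | cyclopentane-1,3-dione | O=C1CCC(=O)C1 | starting material
25 | 2-(hydroxyimino)cyclopentane-1,3-dione | ON=C1C(=O)CCC1=O | intermediate
26 | 2-amino-3-hydroxycyclopent-2-en-1-one hydrochloride | Cl.NC1=C(O)CCC1=O | intermediate
27 | (2E,4E)-5-bromopenta-2,4-dienoyl chloride | Br/C=C/C=C/C(Cl)=O | intermediate (not isolated)
28 | (2E,4E)-5-bromo-N-(2-hydroxy-5-oxocyclopent-1-en-1-yl)penta-2,4-dienamide | Br/C=C/C=C/C(=O)NC1=C(O)CCC1=O | intermediate
29 | acetonide of the target (name as in step 16) | CCCC[C@H](C)C[C@@H](C)/C=C/C(=O)NC1=C[C@@]2(OC(C)(C)O[C@@H]2CC1=O)/C=C/C=C/C=C/C(=O)NC1=C(O)CCC1=O | intermediate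
30 | (2E,4R,6S)-N-[(3S,4R)-3,4-dihydroxy-3-[(1E,3E,5E)-7-[(2-hydroxy-5-oxocyclopent-1-en-1-yl)amino]-7-oxohepta-1,3,5-trien-1-yl]-6-oxocyclohex-1-en-1-yl]-4,6-dimethyldec-2-enamide | CCCC[C@H](C)C[C@@H](C)/C=C/C(=O)NC1=C[C@@](O)(/C=C/C=C/C=C/C(=O)NC2=C(O)CCC2=O)[C@H](O)CC1=O | target

**Step count**
Total: 17 steps. Longest linear sequence: 9 steps (1, 2, 3, 4, 5, 6, 10, 16, 17).

**Steps most likely to fail, with fallbacks**

Step 2 (the new ring expansion; risks are no reaction without strain release, acid-triggered Nazarov-type ionisation of 5, or low ee). The fallback uses known chemistry only, sets out from vinyl bromide 13 and comes back at enone 10. Compound 13 is converted with Mg in THF into vinylmagnesium bromide F1, which adds 1,2 to commercial 4,4-dimethoxycyclohexa-2,5-dien-1-one (COC1(OC)C=CC(=O)C=C1) to give 4,4-dimethoxy-1-vinylcyclohexa-2,5-dien-1-ol F2 after aqueous NH4Cl quench. Aqueous acetic acid unmasks the ketone to give the p-quinol 4-hydroxy-4-vinylcyclohexa-2,5-dien-1-one F3. A desymmetrising oxa-Michael addition with phenylboronic acid and a cinchona-derived thiourea–amine organocatalyst (boronic-acid hemiester as a tethered hydroxide surrogate, a known reaction class for γ-hydroxy enones and 4-hydroxycyclohexadienones) delivers oxygen cis to the tertiary OH and gives the cyclic boronate (3aR,7aS)-7a-ethenyl-2-phenyl-3a,7a-dihydro-1,3,2-benzodioxaborol-5(4H)-one F4; the catalyst pseudo-enantiomer selects the enone face. Transesterification with pinacol releases (4S,5R)-4-ethenyl-4,5-dihydroxycyclohex-2-en-1-one F5, and 2,2-dimethoxypropane/PPTS converts F5 into 10.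

Step 5 (allylic oxidation; risks are a regioisomeric enone, over-oxidation or a low yield). The fallback sets out from 9 and comes back at 10, replacing the one-step radical C–H oxidation by hydroxylation then alcohol oxidation. SeO2 (catalytic) with t-BuOOH in CH2Cl2 hydroxylates the only allylic CH2 by an ene reaction followed by a 2,3-sigmatropic shift, which returns oxygen to the original allylic carbon and leaves the alkene in place. This gives (3aR,7aS)-7a-ethenyl-2,2-dimethyl-3a,4,5,7a-tetrahydro-1,3-benzodioxol-5-ol F6 (both carbinol epimers), and Dess–Martin periodinane or MnO2 oxidises F6 to 10.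

Step 16 (Heck coupling; risks are self-coupling of 28, catalyst poisoning by the acidic enol, or polyene degradation). The fallback sets out from 20 and comes back at 29 by a cross-coupling of two preformed alkenyl partners. OsO4 (catalytic), NaIO4 and 2,6-lutidine in dioxane/H2O cleave only the monosubstituted vinyl group, the most electron-rich alkene, to give the aldehyde (2E,4R,6S)-N-[(3aR,7aS)-7a-formyl-2,2-dimethyl-5-oxo-3a,4,5,7a-tetrahydro-1,3-benzodioxol-6-yl]-4,6-dimethyldec-2-enamide F7. Chromium-mediated stannyl olefination (CrCl2, Bu3SnCHBr2, LiI, THF/DMF) gives the (E)-alkenylstannane (2E,4R,6S)-N-[(3aR,7aR)-2,2-dimethyl-5-oxo-7a-[(E)-2-(tributylstannyl)ethenyl]-3a,4,5,7a-tetrahydro-1,3-benzodioxol-6-yl]-4,6-dimethyldec-2-enamide F8 (same spatial arrangement; only the CIP descriptor changes). Stille coupling of F8 with bromide 28 (Pd2(dba)3, AsPh3, DMF, rt), the bond construction used for this triene in the manumycin family, gives 29.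

**Further compounds**
F1 | step 2 | vinylmagnesium bromide | C=C[Mg]Br
F2 | step 2 | 4,4-dimethoxy-1-vinylcyclohexa-2,5-dien-1-ol | COC1(OC)C=CC(O)(C=C)C=C1
F3 | step 2 | 4-hydroxy-4-vinylcyclohexa-2,5-dien-1-one | O=C1C=CC(O)(C=C)C=C1
F4 | step 2 | (3aR,7aS)-7a-ethenyl-2-phenyl-3a,7a-dihydro-1,3,2-benzodioxaborol-5(4H)-one | C1=C[C@@]2(OB(c3ccccc3)O[C@@H]2CC1=O)C=C
F5 | step 2 | (4S,5R)-4-ethenyl-4,5-dihydroxycyclohex-2-en-1-one | C1=C[C@@](O)(C=C)[C@H](O)CC1=O
F6 | step 5 | (3aR,7aS)-7a-ethenyl-2,2-dimethyl-3a,4,5,7a-tetrahydro-1,3-benzodioxol-5-ol (carbinol epimers) | C1=C[C@@]2(OC(C)(C)O[C@@H]2CC1O)C=C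
F7 | step 16 | (2E,4R,6S)-N-[(3aR,7aS)-7a-formyl-2,2-dimethyl-5-oxo-3a,4,5,7a-tetrahydro-1,3-benzodioxol-6-yl]-4,6-dimethyldec-2-enamide | CCCC[C@H](C)C[C@@H](C)/C=C/C(=O)NC1=C[C@@]2(OC(C)(C)O[C@@H]2CC1=O)C=O
F8 | step 16 | (2E,4R,6S)-N-[(3aR,7aR)-2,2-dimethyl-5-oxo-7a-[(E)-2-(tributylstannyl)ethenyl]-3a,4,5,7a-tetrahydro-1,3-benzodioxol-6-yl]-4,6-dimethyldec-2-enamide | CCCC[C@H](C)C[C@@H](C)/C=C/C(=O)NC1=C[C@@]2(OC(C)(C)O[C@@H]2CC1=O)/C=C/[Sn](CCCC)(CCCC)CCCC
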